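The solid substrate went into solution slowly, and I began from that slowness.

| setting | epsilon | gamma | beta | summer | midnight | winter | dawn | noon |
|---|---|---|---|---|---|---|---|---|
| solid substrate | 0.041 M | 0.18 M | 0.94 M | 0.050 M | 0.10 M | 0.20 M | 0.40 M | 0.80 M |
| remark | run made earlier | run made earlier | run made earlier |  |  |  |  |  |
| time |  |  |  | 6.0 h | 6.0 h | 6.0 h | 6.0 h | 6.0 h |

| run | time / h | target / % | solid substrate / % |
|---|---|---|---|
| epsilon | 0.833 | 12 | 70 |
| epsilon | 1.50 | 30 | 49 |
| epsilon | 2.50 | 59 | 16 |
| epsilon | 3.00 | 71 | 0 |
| gamma | 0.250 | 0 | 100 |
| gamma | 0.500 | 0 | 97 |
| gamma | 1.33 | 6 | 91 |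
| gamma | 3.00 | 18 | 79 |
| beta | 0.250 | 2 | 96 |
| beta | 0.500 | 0 | 100 |
| beta | 1.33 | 0 | 97 |
| beta | 3.00 | 0 | 96 |

(standard deviation of a reading: 1.5 percentage points)

- as a solid, counted per litre of solution: solid substrate
- steps thought possible: starting material -> target; solid substrate <-> starting material
- at the start none of the solid substrate is in solution
- "hardly changes" means that all values lie within two and a half points (for a concentration: within two and a half percent of the largest)

- amount of target at the end, in percent of the solid substrate charged for summer, midnight, winter, dawn, noon, in this order
- the course of these numbers from the first flask to the last (falls, then rises / hardly changes / rises all the way / falls all the way / rises, then falls)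

1. I turned the question round. For the row to hardly change, solid would have to leave in proportion to its charge, so gamma's solid would have to leave 4.39 times as fast as epsilon's.

2. Gamma lost 0.0126 M h⁻¹ up to 3.00 h. I call this F, the feed: the solid substrate entering solution per litre and hour. Epsilon lost 0.0138 M h⁻¹ up to 2.50 h, so the gamma-to-epsilon ratio read 0.913, far from the ratio the opposite outcome needs.

3. Late in gamma, target rose at 0.0129 M h⁻¹, about equal to F. Conversion in gamma was keeping pace, so I took dissolving as the rate-limiting step while solid lasted.

4. Gamma's material that was neither solid nor target at 3.00 h gave a scattered reading of the amount held in solution, D = 0.00540 M. With solid present, and with F and D held fixed, I reckoned target as F·t − D, which at 6.0 h is 0.0702 M.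

5. That gave 70.2 % for midnight, 35.1 % for winter, 17.5 % for dawn and 8.77 % for noon. In summer, F·t is 0.0756 M, more than the charge. By F, summer's solid lasts 3.97 h, so I expected close to 100 % there. One doubt remained: the same reckoning gives beta 3.45 % target at 3.00 h, against a reading of 0 % with scatter 1.5 percentage points.

6. The forecast gave 97 %, 70 %, 34 %, 9 % and 0.5 %, falls all the way, holding that “Heavy loading therefore shuts the reaction down”; it parts from my reckoning at dawn and noon.

7. The flasks gave 99.0 %, 68.7 %, 34.4 %, 17.2 % and 8.59 %: falls all the way.

    starting material → target, rate k1*[starting material]/(1 + ([starting material]/sat1)) (0.0580 M, k = 0.0239 min⁻¹)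
    solid substrate ⇌ starting material, rate k2*(cs2 - [starting material]) while solid is left; crystals form when [starting material] > cs2 (solubility = 0.0760 M, k = 0.00331 min⁻¹)

Midnight's local order, the percent change of its end target, counted in percent of the charge, per percent of charge, was −1.0. Carried to noon at 60.0 h, F reckons 5.50 % of the charge still solid substrate; the noon flask held 2.55 %.

The runs come from a simulation with made-up constants; noise was put on by code.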